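**Retrosynthetic overview**
- C8′–C9′ of the (7E,9E)-diene: Suzuki–Miyaura union of a dioxolane (E)-vinyl iodide with a (1E,4Z)-heptadienyl boronate (from pent-2-yn-1-ol).
- O2–C3 of the 1,2-dioxolane: intramolecular oxa-Michael (5-exo) addition of the C5 tertiary hydroperoxide to a β-methyl enoate, which sets C3; the enoate comes from an HWE reaction on a β-peroxy methyl ketone.
- C5–OOH: invertive Lewis-acid perhydrolysis of an (R)-2,2,4-trisubstituted oxetane, then oxidation of the liberated secondary alcohol.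
- Side-chain C3′–C4′: Cu-catalysed sp3–sp3 coupling of an oxetanylpropyl Grignard reagent (from (R)-linalool) with (E)-5-iodopent-4-enyl tosylate (from pent-4-yn-1-ol).
- Ring order: the oxetane first (temporary carrier of the stereocentre), then the 1,2-dioxolane, the only ring of the target.

Assumption: (R)-(−)-linalool of ≥97% ee is used (checked by chiral GC); its carbinol carbon is the only source of absolute configuration and becomes C5 after one inversion.
Assumption: the methyl-carbinol carbon created in step 3 (and carried in 5–11, 16–19) is an inconsequential epimer mixture, left undefined in names and SMILES; Cp rings are drawn σ-bonded in SMILES.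

**Route**

Step 1
Reactants: 1 (R)-(−)-linalool [(3R)-3,7-dimethylocta-1,6-dien-3-ol]
Product: 3 (3R)-3,7-dimethyloct-6-ene-1,3-diol, via B-alkyl-9-BBN borane 2 (not isolated)
Conditions: 9-BBN (1.5 equiv), THF, 0 °C → rt; then 3 M NaOH, 30% H2O2, 0 °C → rt
Reagents that add atoms: hydrogen peroxide, OO
Why: Anti-Markovnikov hydroboration–oxidation; bulky 9-BBN reacts only with the monosubstituted vinyl group, and the tertiary carbinol stereocentre (future C5) is not touched.

Step 2
Reactants: 3 (3R)-3,7-dimethyloct-6-ene-1,3-diol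
Product: 4 (3R)-3-hydroxy-3,7-dimethyloct-6-enal
Conditions: Dess–Martin periodinane (1.2 equiv), pyridine, CH2Cl2, 0 °C; used crude
Reagents that add atoms: none
Why: Dess–Martin oxidation; only the primary alcohol can be oxidised, and cold buffered conditions avoid dehydration or retro-aldol of the tertiary β-hydroxy aldehyde.

Step 3
Reactants: 4 (3R)-3-hydroxy-3,7-dimethyloct-6-enal
Product: 5 (4R)-4,8-dimethylnon-7-ene-2,4-diol (2RS)
Conditions: MeMgBr (3 equiv), THF, −78 → 0 °C (inverse addition); aq NH4Cl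
Reagents that add atoms: methylmagnesium bromide, C[Mg]Br
Why: Grignard 1,2-addition to the aldehyde; the new carbinol centre forms without control (about 1:1) but is later oxidised to the C3 ketone, so it does not matter.

Step 4
Reactants: 5 (4R)-4,8-dimethylnon-7-ene-2,4-diol (2RS)
Product: 7 (2R)-2,4-dimethyl-2-(4-methylpent-3-en-1-yl)oxetane (4RS), via secondary monotosylate 6 (not isolated)
Conditions: n-BuLi (1.0 equiv), THF, 0 °C; TsCl (1.0 equiv), 0 °C; then n-BuLi (1.1 equiv), 0 → 50 °C
Reagents that add atoms: none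
Why: One-pot selective sulfonylation of the less hindered secondary alkoxide, then intramolecular Williamson etherification (4-exo-tet) by the tertiary alkoxide; the quaternary centre keeps its configuration because its C–O bond is not broken.

Step 5
Reactants: 7 (2R)-2,4-dimethyl-2-(4-methylpent-3-en-1-yl)oxetane (4RS)
Product: 10 3-[(2R)-2,4-dimethyloxetan-2-yl]propan-1-ol, via ozonide 8 (not isolated), via aldehyde 9 (not isolated)
Conditions: O3, CH2Cl2, −78 °C; then MeOH, NaBH4, −78 °C → rt
Reagents that add atoms: ozone, [O-][O+]=O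
Why: Ozonolysis of the trisubstituted alkene with reductive borohydride work-up gives the primary alcohol directly; the oxetane is inert to ozone and hydride.

Step 6
Reactants: 10 3-[(2R)-2,4-dimethyloxetan-2-yl]propan-1-ol
Product: 11 (2R)-2-(3-bromopropyl)-2,4-dimethyloxetane
Conditions: CBr4 (1.2 equiv), PPh3 (1.25 equiv), 2,6-lutidine (0.2 equiv), CH2Cl2, 0 °C
Reagents that add atoms: carbon tetrabromide, BrC(Br)(Br)Br
Why: Appel reaction under neutral conditions converts the primary alcohol to the bromide without acid that could open the oxetane (hydroxymethyl oxetanes are brominated this way).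

Step 7
Reactants: 12 pent-4-yn-1-ol
Product: 13 pent-4-yn-1-yl 4-methylbenzenesulfonate
Conditions: TsCl (1.1 equiv), Et3N (1.5 equiv), DMAP (5 mol %), CH2Cl2, 0 °C → rt
Reagents that add atoms: 4-methylbenzenesulfonyl chloride, Cc1ccc(cc1)S(=O)(=O)Cl
Why: Standard O-sulfonylation of an unhindered primary alcohol.

Step 8
Reactants: 13 pent-4-yn-1-yl 4-methylbenzenesulfonate
Product: 15 (4E)-5-iodopent-4-en-1-yl 4-methylbenzenesulfonate, via alkenylzirconocene 14 (not isolated)
Conditions: Cp2Zr(H)Cl (1.2 equiv), THF, rt, dark; then I2 (1.2 equiv), 0 °C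
Reagents that add atoms: iodine, II
Why: Schwartz syn-hydrozirconation puts Zr on the terminal carbon and iodinolysis proceeds with retention, giving the (E)-1-iodoalkene only; the alkyl tosylate is inert to both reagents.

Step 9
Reactants: 11 (2R)-2-(3-bromopropyl)-2,4-dimethyloxetane; 15 (4E)-5-iodopent-4-en-1-yl 4-methylbenzenesulfonate
Product: 17 (2R)-2-[(7E)-8-iodooct-7-en-1-yl]-2,4-dimethyloxetane (4RS), via Grignard reagent 16 (not isolated)
Conditions: 11, Mg turnings, THF, rt → 40 °C; then added to 15 and Li2CuCl4 (5 mol %), THF, −40 → −10 °C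
Reagents that add atoms: none
Why: Kochi–Schlosser copper-catalysed sp3–sp3 cross-coupling; at low temperature the primary tosylate is alkylated much faster than the alkenyl iodide undergoes exchange or substitution, and the hindered oxetane is not opened.

Step 10
Reactants: 17 (2R)-2-[(7E)-8-iodooct-7-en-1-yl]-2,4-dimethyloxetane (4RS)
Product: 18 (4S,11E)-4-hydroperoxy-12-iodo-4-methyldodec-11-en-2-ol (2RS)
Conditions: anhydrous H2O2 in Et2O (10 equiv), TMSOTf (0.3 equiv), Et2O, −78 → −20 °C
Reagents that add atoms: hydrogen peroxide, OO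
Why: Lewis-acid-promoted perhydrolysis of the oxetane at its more substituted carbon; H2O2 attacks the activated oxonium from the face opposite the leaving oxygen, so the (R)-C–O centre is inverted to the (S)-C–OOH centre needed for C5.

Step 11
Reactants: 18 (4S,11E)-4-hydroperoxy-12-iodo-4-methyldodec-11-en-2-ol (2RS)
Product: 20 (4S,11E)-12-iodo-4-[(2-methoxypropan-2-yl)peroxy]-4-methyldodec-11-en-2-one, via peroxyketal alcohol 19 (not isolated)
Conditions: 2-methoxypropene (1.2 equiv), PPTS (3 mol %), CH2Cl2, 0 °C; then pyridine (5 equiv), Dess–Martin periodinane (1.5 equiv), 0 °C → rt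
Reagents that add atoms: 2-methoxypropene, COC(C)=C
Why: The more nucleophilic hydroperoxide is trapped as the more stable monoperoxyketal (any mixed ketal of the hindered alcohol reverts), then Dess–Martin oxidation of the free secondary alcohol removes the epimeric carbinol without touching the stereocentre.

Step 12
Reactants: 20 (4S,11E)-12-iodo-4-[(2-methoxypropan-2-yl)peroxy]-4-methyldodec-11-en-2-one
Product: 21 methyl (2E,5S,12E)-13-iodo-5-[(2-methoxypropan-2-yl)peroxy]-3,5-dimethyltrideca-2,12-dienoate (2E major; the minor 2Z isomer is carried along)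
Conditions: (MeO)2P(O)CH2CO2Me (2.0 equiv), NaH (1.9 equiv), THF, 0 °C → rt
Reagents that add atoms: trimethyl phosphonoacetate, COC(=O)CP(=O)(OC)OC
Why: Horner–Wadsworth–Emmons olefination of the methyl ketone by the weakly basic phosphonate anion (no free hydride left), which limits enolisation towards the β-peroxy carbon; the E/Z ratio does not matter because both isomers give the same ring closure.

Step 13
Reactants: 21 methyl (2E,5S,12E)-13-iodo-5-[(2-methoxypropan-2-yl)peroxy]-3,5-dimethyltrideca-2,12-dienoate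
Product: 23 methyl 2-[(3R,5S)-5-[(7E)-8-iodooct-7-en-1-yl]-3,5-dimethyl-1,2-dioxolan-3-yl]acetate, via hydroperoxy enoate 22 (not isolated)
Conditions: AcOH/THF/H2O (3:1:1), rt; concentrate; then Et2NH (2 equiv), CF3CH2OH, rt; C3 epimers separated on SiO2/HPLC
Reagents that add atoms: none
Why: Peroxyketal hydrolysis, then base-mediated intramolecular oxa-Michael addition (5-exo-trig) of the tertiary hydroperoxide to the β-methyl enoate closes the 1,2-dioxolane; C5 is carried in as (S), while C3 forms under weak substrate control (expect about 1:1), so the (3R,5S) isomer is separated and the 3S epimer is resubmitted to base for retro-Michael re-equilibration.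

Step 14
Reactants: 24 pent-2-yn-1-ol
Product: 25 (2Z)-pent-2-en-1-ol
Conditions: H2 (1 atm), Lindlar catalyst, quinoline, MeOH, rt
Reagents that add atoms: none
Why: Lindlar semi-hydrogenation adds H2 syn to the alkyne and stops at the (Z)-alkene.

Step 15
Reactants: 25 (2Z)-pent-2-en-1-ol
Product: 26 (2Z)-1-bromopent-2-ene
Conditions: PBr3 (0.4 equiv), pyridine (cat.), Et2O, −10 → 0 °C
Reagents that add atoms: phosphorus tribromide, BrP(Br)Br
Why: Low-temperature bromination of the primary allylic alcohol via its phosphite ester, without allylic transposition or Z→E isomerisation.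

Step 16
Reactants: 26 (2Z)-1-bromopent-2-ene
Product: 27 (4Z)-hept-4-en-1-yne
Conditions: HC≡CMgBr (1.5 equiv), CuCl (5 mol %), THF, 0 → 40 °C; handled as a solution (volatile)
Reagents that add atoms: ethynylmagnesium bromide, C#C[Mg]Br
Why: Copper-catalysed alkynyl–allyl coupling at the α-carbon gives the skipped enyne with the (Z)-alkene retained.

Step 17
Reactants: 27 (4Z)-hept-4-en-1-yne
Product: 28 2-[(1E,4Z)-hepta-1,4-dien-1-yl]-4,4,5,5-tetramethyl-1,3,2-dioxaborolane
Conditions: pinacolborane (1.1 equiv), Cp2Zr(H)Cl (5 mol %), Et3N (10 mol %), neat, 50 °C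
Reagents that add atoms: pinacolborane, CC1(C)OBOC1(C)C
Why: Zirconium-catalysed syn-hydroboration of the terminal alkyne gives the (E)-alkenyl boronate; the internal (Z)-alkene does not react.

Step 18
Reactants: 23 methyl 2-[(3R,5S)-5-[(7E)-8-iodooct-7-en-1-yl]-3,5-dimethyl-1,2-dioxolan-3-yl]acetate; 28 2-[(1E,4Z)-hepta-1,4-dien-1-yl]-4,4,5,5-tetramethyl-1,3,2-dioxaborolane
Product: 29 methyl 2-[(3R,5S)-3,5-dimethyl-5-[(7E,9E,12Z)-pentadeca-7,9,12-trien-1-yl]-1,2-dioxolan-3-yl]acetate (CNP0297319.1)
Conditions: Pd(dppf)Cl2·CH2Cl2 (5 mol %), AsPh3 (10 mol %), Cs2CO3 (2 equiv), THF/DMF/H2O, rt, degassed, dark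
Reagents that add atoms: none
Why: Suzuki–Miyaura sp2–sp2 coupling with retention of both alkene geometries builds the (7E,9E)-diene; mild room-temperature conditions of this kind leave hindered dialkyl peroxides and the skipped (Z)-alkene intact.

**Compound list**

1 | (R)-(−)-linalool, (3R)-3,7-dimethylocta-1,6-dien-3-ol | CC(C)=CCC[C@](O)(C)C=C | starting material
2 | 9-[(3S)-3-hydroxy-3,7-dimethyloct-6-en-1-yl]-9-borabicyclo[3.3.1]nonane (CIP label changes, geometry unchanged; formed in situ) | CC(C)=CCC[C@](O)(C)CCB1C2CCCC1CCC2 | intermediate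
3 | (3R)-3,7-dimethyloct-6-ene-1,3-diol | CC(C)=CCC[C@](O)(C)CCO | intermediate
4 | (3R)-3-hydroxy-3,7-dimethyloct-6-enal | CC(C)=CCC[C@](O)(C)CC=O | intermediate
5 | (4R)-4,8-dimethylnon-7-ene-2,4-diol (2RS) | CC(C)=CCC[C@](O)(C)CC(C)O | intermediate
6 | (4R)-4-hydroxy-4,8-dimethylnon-7-en-2-yl 4-methylbenzenesulfonate (2RS; formed in situ) | CC(C)=CCC[C@](O)(C)CC(C)OS(=O)(=O)c1ccc(C)cc1 | intermediate
7 | (2R)-2,4-dimethyl-2-(4-methylpent-3-en-1-yl)oxetane (4RS) | CC(C)=CCC[C@]1(C)CC(C)O1 | intermediate
8 | 5-{2-[(2R)-2,4-dimethyloxetan-2-yl]ethyl}-3,3-dimethyl-1,2,4-trioxolane (formed in situ) | CC1(C)OOC(CC[C@]2(C)CC(C)O2)O1 | intermediate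
9 | 3-[(2R)-2,4-dimethyloxetan-2-yl]propanal (formed in situ) | O=CCC[C@]1(C)CC(C)O1 | intermediate
10 | 3-[(2R)-2,4-dimethyloxetan-2-yl]propan-1-ol | OCCC[C@]1(C)CC(C)O1 | intermediate
11 | (2R)-2-(3-bromopropyl)-2,4-dimethyloxetane | BrCCC[C@]1(C)CC(C)O1 | intermediate
12 | pent-4-yn-1-ol | C#CCCCO | starting material
13 | pent-4-yn-1-yl 4-methylbenzenesulfonate | C#CCCCOS(=O)(=O)c1ccc(C)cc1 | intermediate
14 | chlorobis(cyclopentadienyl)[(1E)-5-(tosyloxy)pent-1-en-1-yl]zirconium (formed in situ) | Cl[Zr](/C=C/CCCOS(=O)(=O)c1ccc(C)cc1)(C1C=CC=C1)C1C=CC=C1 | intermediate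
15 | (4E)-5-iodopent-4-en-1-yl 4-methylbenzenesulfonate | I/C=C/CCCOS(=O)(=O)c1ccc(C)cc1 | intermediate
16 | {3-[(2R)-2,4-dimethyloxetan-2-yl]propyl}magnesium bromide (formed in situ) | Br[Mg]CCC[C@]1(C)CC(C)O1 | intermediate
17 | (2R)-2-[(7E)-8-iodooct-7-en-1-yl]-2,4-dimethyloxetane (4RS) | I/C=C/CCCCCC[C@]1(C)CC(C)O1 | intermediate
18 | (4S,11E)-4-hydroperoxy-12-iodo-4-methyldodec-11-en-2-ol (2RS) | I/C=C/CCCCCC[C@@](OO)(C)CC(C)O | intermediate
19 | (4S,11E)-12-iodo-4-[(2-methoxypropan-2-yl)peroxy]-4-methyldodec-11-en-2-ol (2RS; formed in situ) | I/C=C/CCCCCC[C@@](OOC(C)(C)OC)(C)CC(C)O | intermediate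
20 | (4S,11E)-12-iodo-4-[(2-methoxypropan-2-yl)peroxy]-4-methyldodec-11-en-2-one | I/C=C/CCCCCC[C@@](OOC(C)(C)OC)(C)CC(C)=O | intermediate
21 | methyl (2E,5S,12E)-13-iodo-5-[(2-methoxypropan-2-yl)peroxy]-3,5-dimethyltrideca-2,12-dienoate | I/C=C/CCCCCC[C@@](OOC(C)(C)OC)(C)C/C(C)=C/C(=O)OC | intermediate
22 | methyl (2E,5S,12E)-5-hydroperoxy-13-iodo-3,5-dimethyltrideca-2,12-dienoate (formed in situ) | I/C=C/CCCCCC[C@@](OO)(C)C/C(C)=C/C(=O)OC | intermediate
23 | methyl 2-[(3R,5S)-5-[(7E)-8-iodooct-7-en-1-yl]-3,5-dimethyl-1,2-dioxolan-3-yl]acetate | I/C=C/CCCCCC[C@@]1(C)C[C@](C)(CC(=O)OC)OO1 | intermediate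
24 | pent-2-yn-1-ol | CCC#CCO | starting material
25 | (2Z)-pent-2-en-1-ol | CC/C=C\CO | intermediate
26 | (2Z)-1-bromopent-2-ene | CC/C=C\CBr | intermediate
27 | (4Z)-hept-4-en-1-yne | CC/C=C\CC#C | intermediate
28 | 2-[(1E,4Z)-hepta-1,4-dien-1-yl]-4,4,5,5-tetramethyl-1,3,2-dioxaborolane | CC/C=C\C/C=C/B1OC(C)(C)C(C)(C)O1 | intermediate
29 | methyl 2-[(3R,5S)-3,5-dimethyl-5-[(7E,9E,12Z)-pentadeca-7,9,12-trien-1-yl]-1,2-dioxolan-3-yl]acetate | CC/C=C\C/C=C/C=C/CCCCCC[C@@]1(C)C[C@](C)(CC(=O)OC)OO1 | target

**Totals**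

Total step count: 18.
Longest linear sequence: 12 steps (1–6, 9–13, 18). The other branches are steps 7–8 (iodoalkenyl tosylate) and steps 14–17 (dienyl boronate).

**Steps most likely to fail, with fallbacks**

Risk at step 9 (coupling next to an alkenyl iodide). Copper/magnesium chemistry may attack the C–I bond or open the oxetane during Grignard formation. The fallback sets out from alcohol 10 and rejoins the route at 17. TsCl/pyridine gives 3-[(2R)-2,4-dimethyloxetan-2-yl]propyl 4-methylbenzenesulfonate F1. Li2CuCl4-catalysed coupling of this tosylate with the Grignard reagent from commercial (5-chloropent-1-yn-1-yl)trimethylsilane gives {8-[(2R)-2,4-dimethyloxetan-2-yl]oct-1-yn-1-yl}trimethylsilane F2. K2CO3/MeOH then gives (2R)-2,4-dimethyl-2-(oct-7-yn-1-yl)oxetane F3. Hydrozirconation–iodination (Cp2Zr(H)Cl, then I2, as in step 8) installs the (E)-iodoalkene only after the C–C coupling and delivers 17.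

Risk at step 12 (HWE on a β-peroxy ketone). During the slow reaction at room temperature, enolisation towards C3 could expel the peroxide (E1cB) or close an epoxy ketone. The fallback sets out from ketone 20 and rejoins at 21. It is a kinetic Peterson olefination: the lithium enolate of methyl (trimethylsilyl)acetate (LDA, THF, −78 °C) adds to the carbonyl within minutes. The adduct methyl (5S,12E)-3-hydroxy-13-iodo-5-[(2-methoxypropan-2-yl)peroxy]-3,5-dimethyl-2-(trimethylsilyl)tridec-12-enoate F4 (as its lithium alkoxide, not isolated) loses silanolate on warming to 0 °C and gives 21 as an E/Z mixture.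

Risk at step 18 (Pd/base next to the O–O bond and the β-peroxy ester). Aqueous base could trigger retro-Michael opening, phosphine/Pd could reduce the peroxide, or the skipped dienyl boronate could protodeboronate. The fallback sets out from enyne 27 (with iodide 23) and rejoins at 29. Hydrozirconation of 27 (Cp2Zr(H)Cl) and transmetalation with Bu3SnCl gives tributyl[(1E,4Z)-hepta-1,4-dien-1-yl]stannane F5. A base-free Stille coupling of this stannane with 23 (Pd2(dba)3, AsPh3, NMP, rt) gives 29.

**Further compounds**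

F1 | step 9 | 3-[(2R)-2,4-dimethyloxetan-2-yl]propyl 4-methylbenzenesulfonate | Cc1ccc(cc1)S(=O)(=O)OCCC[C@]1(C)CC(C)O1
F2 | step 9 | {8-[(2R)-2,4-dimethyloxetan-2-yl]oct-1-yn-1-yl}trimethylsilane | C[Si](C)(C)C#CCCCCCC[C@]1(C)CC(C)O1
F3 | step 9 | (2R)-2,4-dimethyl-2-(oct-7-yn-1-yl)oxetane | C#CCCCCCC[C@]1(C)CC(C)O1
F4 | step 12 | methyl (5S,12E)-3-hydroxy-13-iodo-5-[(2-methoxypropan-2-yl)peroxy]-3,5-dimethyl-2-(trimethylsilyl)tridec-12-enoate | I/C=C/CCCCCC[C@@](OOC(C)(C)OC)(C)CC(C)(O)C(C(=O)OC)[Si](C)(C)C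
F5 | step 18 | tributyl[(1E,4Z)-hepta-1,4-dien-1-yl]stannane | CC/C=C\C/C=C/[Sn](CCCC)(CCCC)CCCC
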